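Decide which number earns a measurement before you reckon the alder run, and hold each against the flat case, order zero, where the charge leaves the rate unchanged. Take the first reading of the ash run as a rate, 0.0134 M min⁻¹, and call the product a flask makes at that steady rate the zero-order line.

common to all: catalyst 0.00100 M
- ash: starting material 0.500 M; partner 1.00 M
- larch: starting material 0.200 M; partner 0.700 M
- cedar: starting material 0.500 M; partner 1.00 M; product 0.250 M
- birch: starting material 0.500 M; partner 1.50 M
- alder: starting material 1.50 M; partner 1.00 M; time 50 min

| run | time / min | [product] / M |
|---|---|---|
| ash run | 10 | 0.134 |
| ash run | 20 | 0.248 |
| ash run | 30 | 0.328 |
| ash run | 40 | 0.392 |
| ash run | 50 | 0.435 |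
| larch run | 10 | 0.076 |
| larch run | 20 | 0.124 |
| larch run | 30 | 0.153 |
| larch run | 40 | 0.174 |
| larch run | 50 | 0.177 |
| cedar run | 10 | 0.379 |
| cedar run | 20 | 0.492 |
| cedar run | 30 | 0.578 |
| cedar run | 40 | 0.640 |
| cedar run | 50 | 0.687 |
| birch run | 10 | 0.141 |
| birch run | 20 | 0.272 |
| birch run | 30 | 0.377 |
| birch run | 40 | 0.439 |
| birch run | 50 | 0.484 |

(scatter of a reading: 0.003 M)

- order of the initial rate in [partner], near the charge of the ash run, the rate being that where two percent of its starting material are product
- order of the initial rate in [starting material], near the charge of the ash run, the rate being that where two percent of its starting material are product (one fixed amount of product, the same in the runs compared)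
- the larch run starts with 0.300 M less of starting material and of partner than the ash run, and with no product. Compared where both hold the same amount of starting material, once fifteen percent of what the larch run was charged with has turned into product, is the larch run faster, slower or alike (within a tenth)?
- product in the alder run at 50 min, as a share of the starting material charged

- Overall: starting material + partner -> product, with catalyst as catalyst.
- Constant volume, constant temperature.
- Readings of a species count what is bound in complexes too.
- "The second partner" is partner.
- An order is taken over about fifteen percent of the charge, up and down.

Lay the line on the alder run first:

product on the line at 50 min = 0.670 M, a share of 44.7 %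

Now test each number in turn. The scatter hardly counts, since one standard deviation on that first reading is 2.24 % of it, or 1 percentage point on the alder share. Added product can be set aside, since the cedar run gains 0.129 M in its first 10 min against 0.134 M in the ash run. Partner counts a little, so read its order from the birch and ash runs at 20 min:

order in partner = 0.228
mean c(partner) on the line = 0.665 M, so the rate is multiplied by 0.911

Starting material counts most. Its mean on the line is 1.17 M, against 0.433 M early in the ash run. Correct the first readings of the larch and ash runs for partner:

order in starting material, read between their charges = 0.530

Carried upward, that reading gives a share of 69.0 %, more than the 66.7 % that partner, the limiting reagent here, allows, so do not carry it. Order zero gives 40.7 %. For any order from zero up, then, the alder share lies between 40.7 % and the ceiling of 66.7 %, and the readings do not narrow this further, because the alder charge of 1.50 M is higher than any charge of starting material in the runs, so the order up there is unread. As a judgement and not a result, take the line's 44.7 % as the working figure, nearer the low end of that range.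

The forecast gives 0.2 for partner, 0.42 for starting material, faster for the larch run and 48 % for the alder run, with the words “Starting material shows saturation”. Its share is higher than mine.

    catalyst + starting material ⇌ catalyst-substrate complex, settled at all times (2.410 L mol⁻¹)
    catalyst-substrate complex + partner ⇌ ternary complex, settled at all times (11.80 L mol⁻¹)
    ternary complex → product + catalyst (16.26 min⁻¹)
    2 catalyst ⇌ resting dimer, settled at all times (7720 L mol⁻¹)

The flask gives 0.23 and 0.16 for the orders, alike for the larch run at a ratio of 1.0, and 44.0 % for the alder run. The order in starting material is lower than the forecast's by a factor of 2.57. The alder run's 0.660 M of product lies 0.0106 M below the zero-order line. In the birch run the line puts half of the starting material charged at 18.7 min, and the birch run reached it at 18.5 min.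

(All runs stem from a simulated flask for substances that don't exist; noise was put on by code.)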